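The constants were chosen freely, and the outcome is calculated.

You ran dusk and ask whether its neighbours with more reagent hold more target at the end of the run.

| setting | dusk | spring | noon | midnight | summer |
|---|---|---|---|---|---|
| substrate | 0.039 M | 0.039 M | 0.039 M | 0.039 M | 0.039 M |
| reagent | 1.50 equiv | 2.50 equiv | 3.00 equiv | 5.00 equiv | 8.00 equiv |
| catalyst | 0.2 mol% | 0.2 mol% | 0.2 mol% | 0.2 mol% | 0.2 mol% |
| time | 2.5 min | 2.5 min | 2.5 min | 2.5 min | 2.5 min |

    substrate + reagent ⇌ isomer of the product (K1 = 3600 M⁻¹, k1 = 0.14 M⁻¹ s⁻¹)
    substrate + reagent ⇌ target (K2 = 16 M⁻¹, k2 = 0.26 M⁻¹ s⁻¹)
    catalyst + target → catalyst + over-reaction product (k3 = 53 M⁻¹ s⁻¹)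
    target + catalyst ⇌ isomer of the product + catalyst, rate k4*[catalyst]*[target] forward; the back reaction follows from the equilibrium constant (k4 = 110 M⁻¹ s⁻¹)

- "hardly changes" means that all values lie within two and a half points (for a concentration: within two and a half percent of the largest)
- run time (dusk): 2.5 min

1. [target] at the end for dusk, spring, noon, midnight, summer, in this order
2. how the row runs (rises, then falls / falls, then rises / hardly changes / falls all the way / rises all the way)

We work in fractions of the substrate charged. The catalyst is not consumed, so target's loss is pseudo-first-order: it returns to substrate at 0.0163 s⁻¹ and drains through the catalyst at 0.0127 s⁻¹. These add up to 0.0290 s⁻¹, the same in every flask because the substrate concentration and the loading are. That makes target's lifetime 34.5 s, shorter than the run of 150 s, so by the end target should trail the substrate that feeds it.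

Set its making from substrate equal to this loss and time drops out. We call the result the holding ratio, the target fraction over the substrate fraction at which target stops growing, with the trickle back from the isomer set aside. At the charged reagent it is 0.525 for dusk and 2.80 for summer.

The holding ratio grows in step with reagent, but on a rough forward count the substrate left shrinks exponentially with it. Counted forward at the charged reagent, dusk, the flask with the least reagent, already has an exponent of 3.51, above one. Past one, on that count, the product of the two falls with more reagent. So we expect a row that falls all the way, and we give no figure.

The forecast differs from us. It reads 0.0033 M, 0.0034 M, 0.0034 M, 0.0028 M, 0.0022 M, shape rises, then falls, and adds: “the rise at the low end is too small for me to be sure of it”.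

The flask gives 0.00359 M, 0.00354 M, 0.00334 M, 0.00268 M, 0.00227 M: falls all the way, so the forecast's row stands within its margin and its shape does not. At the end of dusk, target is made at 0.361 of the rate it is used up, each step taken net. With the reagent left at that moment, the holding ratio of dusk becomes 0.263, and the flask stood higher than that, at 0.367. In summer it becomes 2.45, and the flask stood at 5.60.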